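We have 5 questions about 4 set-ups, and we answer them by following one molecule of substrate through its chances.

| flask | substrate | catalyst | remark | time |
|---|---|---|---|---|
| midnight | 0.10 M | 50 µM | run made earlier |  |
| summer | 0.10 M | 34 µM | run made earlier |  |
| autumn | 0.10 M | 75 µM | run made earlier |  |
| dawn | 0.20 M | 50 µM | run made earlier |  |
| oak | 0.10 M (fed, over 3.00 d) | 50 µM | all but substrate at the start; substrate goes in evenly over 3.00 d, the run ends at 3.0 d | 3.0 d |
| elm | 0.10 M | 50 µM | a closed flask charged with all of it at once and left for 3.0 d | 3.0 d |
| ash | 0.10 M | 50 µM | a single well-mixed tank run continuously and read at steady state, 3.0 d in it on average |  |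
| cedar | 0.10 M | 50 µM | one stirred flow tank at steady state, fed with the mixture as stated, mean residence time 15.0 d |  |

midnight run (percent of the substrate charged)

| time / d | target / % |
|---|---|
| 0.250 | 5.7 |
| 0.833 | 26.1 |
| 1.25 | 37.3 |
| 2.00 | 52.0 |
| 3.00 | 61.6 |

summer run (percent of the substrate charged)

| time / h | target / % |
|---|---|
| 8.00 | 7.6 |
| 15.0 | 13.4 |
| 25.0 | 23.2 |
| 30.0 | 27.7 |
| 40.0 | 35.3 |

autumn run (percent of the substrate charged)

| time / h | target / % |
|---|---|
| 4.00 | 4.2 |
| 10.0 | 16.4 |
| 20.0 | 36.5 |
| 30.0 | 48.6 |
| 40.0 | 58.4 |

dawn run (percent of the substrate charged)

| time / h | target / % |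
|---|---|
| 4.00 | 4.0 |
| 10.0 | 11.7 |
| 20.0 | 26.3 |
| 30.0 | 37.1 |
| 40.0 | 45.6 |

(readings scatter by 1 percentage point)

- the set-up with the highest amount of target at the outlet or at the end, in percent of the substrate put in ("none" if the first two lie within 2 percentage points) (oak / elm / ash / cedar / none)
- amount of target at the outlet or at the end, in percent of the substrate put in, oak
- amount of target at the outlet or at the end, in percent of the substrate put in, elm
- amount of target at the outlet or at the end, in percent of the substrate put in, ash
- amount of target at the outlet or at the end, in percent of the substrate put in, cedar

- the stated concentrations are those of everything mixed, before any reaction; amounts are the same in each set-up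
- the feed brings no volume worth counting
- the earlier runs were made in a closed, stirred flask

We read the bend of the midnight run as the approach to a ceiling, so we write its rate as a catch rate times the distance still to that ceiling. Comparing the rise from 0.250 d to 1.25 d with the rise from 2.00 d to 3.00 d gives a catch rate, a pseudo-first-order constant at [catalyst] = 50 µM, of 0.623 d⁻¹, and a ceiling of 72.2%.

In a tank, we take a molecule to be caught at that rate and washed out at one over the residence time, so its chance of being caught is the catch rate divided by the sum of these two rates. For cedar that chance is 90.3%, since catching is faster than washing out. Ceiling times chance gives cedar 65.2%, against the 61.6% that midnight read at 3.00 d, which is elm's charge and time. That lead is 3.6 percentage points, against a margin of 2 points, and the ceiling is the weak link.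

So we reforge it from different readings. The autumn run gives a catch rate of 0.0381 h⁻¹, which is 0.609 d⁻¹ when scaled to midnight's catalyst, and a ceiling of 79.2%. The mean of these two readings of the ceiling is the fork share 75.7%, our estimate of the chance that a molecule of substrate, once caught, counts as target, its selectivity. We commit to cedar at 68.4%, above the midnight reading for elm's charge and time, and to ash at 49.3%.

The forecast names elm, with oak 38.2%, elm 61.5%, ash 43.5% and cedar 37% (range 31% to 68%). On the cause of the bend it says: “The data cannot separate these, though I favour over-reaction.”

The flask gives oak 38.5%, elm 63.5%, ash 47.6% and cedar 69.4%, so the best is cedar.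

    substrate → uncatalysed product (k = 0.00110 min⁻¹)
    substrate → intermediate (k = 0.00390 min⁻¹)
    catalyst + intermediate → catalyst + target (k = 8.20 M⁻¹ min⁻¹)

With the reaction of substrate to uncatalysed product struck out, cedar gives 88.8%, beside our catch chance of 90.3%. For ash at 3 times its residence time we reckon a catch chance of 84.9%, and the fork share turns that into 64.3%; the tank gives 64.6%.

All runs stem from a simulated flask on assumed constants; noise was put on by code.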